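## Retrosynthetic overview

1. Agrimol C ⇒ two identical wing aldehydes + bought butyrylphloroglucinol. Both ArCH2–Ar bonds come from the aldehyde carbon of the wing by reduction and ortho-quinone-methide alkylation (last step).
2. Wing aldehyde ⇒ the C(=O)–CH2 bond of its butanoyl group is cut to an acyl anion (lithiated 2-aryl-1,3-dithiane) and 1-iodopropane. This is the key bond; the dithiane then stays on as a ketone mask.
3. Phenol pattern ⇒ a formyl group on the last free ring position steers BCl3 to its two ortho methyl ethers only. All ring oxygens and the C-methyl group come from 2,4,6-trimethoxytoluene.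
4. Rings: none is built. The three benzene rings and the temporary dithiane ring are bought; the dithiane is attached in step 1 and removed in step 4.

Assumption: the SMILES has no stereocentre or other stereogenic element, so agrimol C is achiral and no stereocontrol is needed; the three starting materials are taken as bought.

## Route

Step 1
Reactants: 1 2,4,6-trimethoxytoluene; 2 1,3-dithiane
Product: 4 2-(2,4,6-trimethoxy-3-methylphenyl)-1,3-dithiane, via 2-chloro-1,3-dithiane 3 (not isolated)
Conditions: 2, NCS (1.0 equiv), CH2Cl2, 0 °C → rt; then 1, ZnCl2 (5 mol %), 0 °C → rt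
Reagents that add atoms: none
Why: Friedel–Crafts-type electrophilic aromatic substitution with a masked formyl cation: the C–Cl bond of 3 is activated by its two sulfur atoms and the very electron-rich arene 1 attacks it at one of its two equivalent free positions, so a single regioisomer forms and no stereocentre is created.

Step 2
Reactants: 4 2-(2,4,6-trimethoxy-3-methylphenyl)-1,3-dithiane
Product: 8 2,4,6-trimethoxy-3-methyl-5-(2-propyl-1,3-dithian-2-yl)benzaldehyde, via lithiated dithiane 5 (not isolated), via propyl dithiane 6 (not isolated), via aryllithium 7 (not isolated)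
Conditions: n-BuLi (1.05 equiv), THF, −78 → −30 °C; 1-iodopropane (1.05 equiv), −78 → 0 °C; n-BuLi (1.5 equiv), TMEDA, 0 °C; DMF, 0 °C → rt; H2O
Reagents that add atoms: 1-iodopropane CCCI; N,N-dimethylformamide CN(C)C=O
Why: Corey–Seebach umpolung then directed ortho-metalation in one flask: the sulfur-stabilised carbanion 5 is an acyl anion equivalent that forms the C(=O)–CH2 bond of the future butanoyl group by SN2 attack on 1-iodopropane (two carbons that are both electrophilic in their normal guise), and the only ring hydrogen of 6, acidified by two flanking methoxy groups, is then removed to give 7, which is formylated by DMF (Bouveault-type formylation) at the future bridge position without creating a stereocentre.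

Step 3
Reactants: 8 2,4,6-trimethoxy-3-methyl-5-(2-propyl-1,3-dithian-2-yl)benzaldehyde
Product: 9 2,6-dihydroxy-4-methoxy-3-methyl-5-(2-propyl-1,3-dithian-2-yl)benzaldehyde
Conditions: BCl3 (5 equiv), CH2Cl2, −78 °C → rt; aq. NaHCO3
Reagents that add atoms: none
Why: Carbonyl-directed (chelation-controlled) ortho-demethylation of aryl methyl ethers: BCl3 held on the aldehyde oxygen reaches each of the two flanking methoxy groups through a six-membered chelate, while the methoxy group para to the aldehyde has no such assistance and the ketone is silent as its dithiane, so exactly the two ethers next to the future bridge carbon are cleaved and no stereocentre is involved.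

Step 4
Reactants: 9 2,6-dihydroxy-4-methoxy-3-methyl-5-(2-propyl-1,3-dithian-2-yl)benzaldehyde
Product: 10 3-butanoyl-2,6-dihydroxy-4-methoxy-5-methylbenzaldehyde
Conditions: HgCl2 (2.2 equiv), CaCO3 (2.5 equiv), MeCN/H2O (4:1), 50 °C
Reagents that add atoms: water O
Why: Thiophilic hydrolysis of the dithioacetal, the unmasking half of the Corey–Seebach sequence: divalent mercury binds both sulfur atoms, water replaces them at the benzylic carbon and relief of strain at this fully flanked quaternary centre drives release of the ketone, while phenols, aldehyde and methyl ether are untouched and no stereocentre arises.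

Step 5
Reactants: 10 3-butanoyl-2,6-dihydroxy-4-methoxy-5-methylbenzaldehyde (2 equiv); 11 1-(2,4,6-trihydroxyphenyl)butan-1-one (1 equiv)
Product: 15 agrimol C, via benzylic alcohol 12 (not isolated), via ortho-quinone methide 13 (not isolated), via mono-adduct 14 (not isolated)
Conditions: 10, NaBH4 (0.5 equiv per 10), THF/EtOH, −10 °C; then 11, AcOH, 0 → 40 °C
Reagents that add atoms: none
Why: Chemoselective borohydride reduction followed by ortho-quinone methide Friedel–Crafts (Michael-type) alkylation: NaBH4 reduces only the aldehyde (the chelated, doubly flanked aryl ketone is far less electrophilic) to salicyl alcohol 12, acid turns 12 into 13, and 13 is captured by the two free and equivalent nucleophilic ring positions of 11 one after the other via 14, the wing having no free ring position of its own, so both methylene bridges form regiospecifically and the achiral target results.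

## Compound list

1 | 2,4,6-trimethoxytoluene (1,3,5-trimethoxy-2-methylbenzene) | Cc1c(OC)cc(OC)cc1OC | starting material
2 | 1,3-dithiane | C1CSCSC1 | starting material
3 | 2-chloro-1,3-dithiane | ClC1SCCCS1 | intermediate
4 | 2-(2,4,6-trimethoxy-3-methylphenyl)-1,3-dithiane | COc1cc(OC)c(C2SCCCS2)c(OC)c1C | intermediate
5 | 2-lithio-2-(2,4,6-trimethoxy-3-methylphenyl)-1,3-dithiane | [Li]C1(c2c(OC)cc(OC)c(C)c2OC)SCCCS1 | intermediate
6 | 2-propyl-2-(2,4,6-trimethoxy-3-methylphenyl)-1,3-dithiane | CCCC1(c2c(OC)cc(OC)c(C)c2OC)SCCCS1 | intermediate
7 | [2,4,6-trimethoxy-3-methyl-5-(2-propyl-1,3-dithian-2-yl)phenyl]lithium | [Li]c1c(OC)c(C)c(OC)c(C2(CCC)SCCCS2)c1OC | intermediate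
8 | 2,4,6-trimethoxy-3-methyl-5-(2-propyl-1,3-dithian-2-yl)benzaldehyde | O=Cc1c(OC)c(C)c(OC)c(C2(CCC)SCCCS2)c1OC | intermediate
9 | 2,6-dihydroxy-4-methoxy-3-methyl-5-(2-propyl-1,3-dithian-2-yl)benzaldehyde | O=Cc1c(O)c(C)c(OC)c(C2(CCC)SCCCS2)c1O | intermediate
10 | 3-butanoyl-2,6-dihydroxy-4-methoxy-5-methylbenzaldehyde | CCCC(=O)c1c(O)c(C=O)c(O)c(C)c1OC | intermediate
11 | 1-(2,4,6-trihydroxyphenyl)butan-1-one (butyrylphloroglucinol) | CCCC(=O)c1c(O)cc(O)cc1O | starting material
12 | 1-[2,4-dihydroxy-3-(hydroxymethyl)-6-methoxy-5-methylphenyl]butan-1-one | CCCC(=O)c1c(O)c(CO)c(O)c(C)c1OC | intermediate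
13 | 4-butanoyl-3-hydroxy-5-methoxy-6-methyl-2-methylidenecyclohexa-3,5-dien-1-one | C=C1C(=O)C(C)=C(OC)C(C(=O)CCC)=C1O | intermediate
14 | 1-[3-[(3-butanoyl-2,6-dihydroxy-4-methoxy-5-methylphenyl)methyl]-2,4,6-trihydroxyphenyl]butan-1-one | CCCC(=O)c1c(O)cc(O)c(Cc2c(O)c(C)c(OC)c(C(=O)CCC)c2O)c1O | intermediate
15 | agrimol C, 1-[3,5-bis[(3-butanoyl-2,6-dihydroxy-4-methoxy-5-methylphenyl)methyl]-2,4,6-trihydroxyphenyl]butan-1-one | CCCC(=O)c1c(O)c(Cc2c(O)c(C)c(OC)c(C(=O)CCC)c2O)c(O)c(Cc2c(O)c(C)c(OC)c(C(=O)CCC)c2O)c1O | target

## Step count and weak points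

Total step count: 5. Longest linear sequence: 5 steps (1 → 4 → 8 → 9 → 10 → 15); 2 and 11 are bought.

The three steps most likely to fail:

**Step 2.** The SN2 alkylation takes place at a carbanion flanked by two sulfur atoms and a doubly ortho-substituted arene, and the second n-BuLi charge may attack sulfur instead of the ring hydrogen. Fallback: set out from 4, lithiate as before and trap 5 with allyl bromide, a far more reactive SN2 partner, to give 2-(prop-2-en-1-yl)-2-(2,4,6-trimethoxy-3-methylphenyl)-1,3-dithiane F1. Saturate the alkene with diimide (TsNHNH2, NaOAc, aq. THF, reflux; sulfur rules out Pd/H2) to reach 6, which is now isolated. Then formylate 6 by electrophilic substitution (Vilsmeier–Haack, POCl3/DMF, 70 °C) instead of by lithiation; this comes back to the route at 8.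

**Step 3.** BCl3 also binds the dithiane sulfur atoms and may open the dithiane or stop at the mono-phenol. Fallback: set out from 8 and remove the dithiane first (HgCl2, CaCO3, aq. MeCN) to give 3-butanoyl-2,4,6-trimethoxy-5-methylbenzaldehyde F2. Then demethylate F2 with BCl3 using two directing carbonyl groups: the more Lewis-basic ketone should chelate boron with the ether it shares with the aldehyde, leaving the aldehyde to deliver boron to the ether next to the C-methyl group. This regiochemical outcome is less certain than in the main route. It gives 10 directly and comes back to the route there, bypassing 9.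

**Step 5.** Residual hydride can reduce 13 to a C-methyl group, and acid can scramble methylene bridges. Fallback: set out from 10; reductive amination with dimethylamine (Me2NH·HCl, NaBH(OAc)3, ClCH2CH2Cl, rt) gives the Mannich base 1-[3-[(dimethylamino)methyl]-2,4-dihydroxy-6-methoxy-5-methylphenyl]butan-1-one F3, an isolable, hydride-free precursor of 13. Heating F3 (2 equiv) with 11 in dioxane at 90 °C expels the amine and forms the two bridges thermally; this comes back to the route at 15.

## Further compounds

F1 | step 2 | 2-(prop-2-en-1-yl)-2-(2,4,6-trimethoxy-3-methylphenyl)-1,3-dithiane | C=CCC1(c2c(OC)cc(OC)c(C)c2OC)SCCCS1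
F2 | step 3 | 3-butanoyl-2,4,6-trimethoxy-5-methylbenzaldehyde | CCCC(=O)c1c(OC)c(C=O)c(OC)c(C)c1OC
F3 | step 5 | 1-[3-[(dimethylamino)methyl]-2,4-dihydroxy-6-methoxy-5-methylphenyl]butan-1-one | CCCC(=O)c1c(O)c(CN(C)C)c(O)c(C)c1OC
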